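**Retrosynthetic overview**

1. Target 24 ⇐ global desilylation of 23 ⇐ acylation of the only free hydroxyl (C8–OH) of macrocycle 19 with protected acid 22.
2. 19 ⇐ ring closure at C9–C10 from the open-chain bis-epoxy alkyne 17 by an intramolecular nickel-catalysed reductive epoxide–alkyne coupling. One operation builds the ten-membered carbocycle and the E-C1=C10 trisubstituted olefin, and frees C8–OH.
3. Enabling feature: the C8(O)–C9H2–C10(CH3)=C1H unit, a carbinol β to the methyl-bearing sp2 ring carbon, is the retron of a syn H/C addition of a terminal oxirane across a methyl-capped alkyne. The trans C4–C5 oxirane is a second rigid element, 1,5 to the new E olefin, so the product is an unstrained epoxygermacrene-type cyclodecene.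
4. 17 ⇐ three stereo-defining operations on a linear chain: Sharpless epoxidation (C4, C5), matched (E)-allylboration (C6, C7), hydroxyl-directed vanadium epoxidation (C8).
5. Order of ring formation: oxirane C4–C5–O (step 4), oxirane C8–C9–O (step 8, consumed in step 10), ten-membered ring C1–C10 (step 10).

Key step: step 10

Remark: germacrane numbering is used throughout (ring C1–C10; C10 carries the olefinic methyl, C4 the oxirane methyl, C7 the isopropyl group). Compound 11 is used as the racemate, since its stereocentre is lost in step 6.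

**Route**

Step 1
Reactants: 1 pent-3-yn-1-ol
Product: 2 5-bromopent-2-yne
Conditions: CBr4, PPh3, CH2Cl2, 0 °C
Reagents that add atoms: carbon tetrabromide, BrC(Br)(Br)Br
Why: Appel reaction, SN2 displacement of the primary oxyphosphonium by bromide; no stereocentre is involved.

Step 2
Reactants: 2 5-bromopent-2-yne; 3 ethyl but-2-ynoate
Product: 7 ethyl (2E)-3-methyloct-2-en-6-ynoate, via pent-3-yn-1-ylmagnesium bromide 4 (not isolated), via pent-3-yn-1-ylcopper 5 (not isolated), via alkenylcopper adduct 6 (not isolated)
Conditions: Mg, THF, 40 °C; CuBr·SMe2, THF, −78 °C; then 3, −78 to −40 °C; aq. NH4Cl, −78 °C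
Reagents that add atoms: none
Why: Stereospecific syn carbocupration (conjugate addition) of the alkylcopper to the ynoate and protonation with retention should give the (E)-enoate with the chain trans to the ester, which later fixes the trans C4–C5 oxirane.

Step 3
Reactants: 7 ethyl (2E)-3-methyloct-2-en-6-ynoate
Product: 8 (2E)-3-methyloct-2-en-6-yn-1-ol
Conditions: i-Bu2AlH (2.2 equiv), CH2Cl2, −78 °C; Rochelle salt work-up
Reagents that add atoms: none
Why: 1,2-Reduction of an α,β-unsaturated ester with DIBAL-H gives the allylic alcohol without touching the alkyne or the olefin geometry.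

Step 4
Reactants: 8 (2E)-3-methyloct-2-en-6-yn-1-ol
Product: 9 [(2R,3R)-3-methyl-3-(pent-3-yn-1-yl)oxiran-2-yl]methanol
Conditions: Ti(OiPr)4 (10 mol%), D-(−)-diethyl tartrate (12 mol%), t-BuOOH, 4 Å MS, CH2Cl2, −20 °C
Reagents that add atoms: tert-butyl hydroperoxide, CC(C)(C)OO
Why: Sharpless asymmetric epoxidation of a geraniol-type allylic alcohol; the D-(−)-tartrate ligand controls the face and should set C4 (R) and C5 (R), the E olefin giving the trans oxirane.

Step 5
Reactants: 9 [(2R,3R)-3-methyl-3-(pent-3-yn-1-yl)oxiran-2-yl]methanol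
Product: 10 (2S,3R)-3-methyl-3-(pent-3-yn-1-yl)oxirane-2-carbaldehyde
Conditions: TEMPO (10 mol%), PhI(OAc)2, CH2Cl2, 23 °C
Reagents that add atoms: none
Why: Oxoammonium-mediated oxidation of the primary alcohol stops at the aldehyde and should leave the oxirane and the configuration at C5 untouched (the descriptor changes only by priority).

Step 6
Reactants: 11 4-methylpent-1-en-3-ol; 12 bis(pinacolato)diboron
Product: 13 2-[(2E)-4-methylpent-2-en-1-yl]-4,4,5,5-tetramethyl-1,3,2-dioxaborolane
Conditions: [Pd(MeCN)4](BF4)2 (5 mol%), DMSO–MeOH, 40 °C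
Reagents that add atoms: none
Why: Palladium-catalysed borylation of an allylic alcohol through a syn π-allylpalladium intermediate should place boron on the unhindered terminus and give the linear (E)-allylboronate.

Step 7
Reactants: 10 (2S,3R)-3-methyl-3-(pent-3-yn-1-yl)oxirane-2-carbaldehyde; 13 2-[(2E)-4-methylpent-2-en-1-yl]-4,4,5,5-tetramethyl-1,3,2-dioxaborolane
Product: 15 (1R,2R)-1-[(2R,3R)-3-methyl-3-(pent-3-yn-1-yl)oxiran-2-yl]-2-(propan-2-yl)but-3-en-1-ol, via pinacol borate ester 14 (not isolated)
Conditions: (R)-3,3′-bis(2,4,6-triisopropylphenyl)-1,1′-binaphthyl-2,2′-diyl hydrogen phosphate (5 mol%), 4 Å MS, toluene, −30 °C; aq. NaHCO3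
Reagents that add atoms: none
Why: Chiral phosphoric acid-catalysed allylboration through a closed chair transition state, in which the (E)-boronate should give the C6/C7 anti relationship and the (R)-catalyst is expected to steer attack to the re face of the aldehyde, the face also preferred by the dipole-minimised conformation of the α,β-epoxy aldehyde (matched, C6 R).

Step 8
Reactants: 15 (1R,2R)-1-[(2R,3R)-3-methyl-3-(pent-3-yn-1-yl)oxiran-2-yl]-2-(propan-2-yl)but-3-en-1-ol
Product: 16 (1R,2S)-3-methyl-1-[(2R,3R)-3-methyl-3-(pent-3-yn-1-yl)oxiran-2-yl]-2-[(2S)-oxiran-2-yl]butan-1-ol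
Conditions: VO(acac)2 (5 mol%), t-BuOOH, CH2Cl2, 0 to 23 °C
Reagents that add atoms: tert-butyl hydroperoxide, CC(C)(C)OO
Why: Hydroxyl-directed vanadium epoxidation of an anti homoallylic alcohol through a chair-like vanadate ester, with the C6 substituent and the C7 isopropyl group both equatorial, should deliver oxygen syn to the C6 hydroxyl and anti to isopropyl, setting C8.

Step 9
Reactants: 16 (1R,2S)-3-methyl-1-[(2R,3R)-3-methyl-3-(pent-3-yn-1-yl)oxiran-2-yl]-2-[(2S)-oxiran-2-yl]butan-1-ol
Product: 17 triethyl{(1R,2R)-3-methyl-1-[(2R,3R)-3-methyl-3-(pent-3-yn-1-yl)oxiran-2-yl]-2-[(2S)-oxiran-2-yl]butoxy}silane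
Conditions: Et3SiCl, imidazole, DMF, 0 to 23 °C
Reagents that add atoms: chlorotriethylsilane, CC[Si](CC)(CC)Cl
Why: Silylation of the secondary alcohol under non-acidic conditions masks O6, so that the hydroxyl freed in the key step is the only one available for acylation.

Step 10
Reactants: 17 triethyl{(1R,2R)-3-methyl-1-[(2R,3R)-3-methyl-3-(pent-3-yn-1-yl)oxiran-2-yl]-2-[(2S)-oxiran-2-yl]butoxy}silane
Product: 19 (1(10)E,4R,5R,6R,7R,8R)-4,5-epoxy-6-[(triethylsilyl)oxy]germacr-1(10)-en-8-ol, via macrocyclic diethylborinate 18 (not isolated)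
Conditions: Ni(cod)2 (20 mol%), PBu3 (40 mol%), Et3B (4 equiv), t-BuOMe, syringe-pump addition of 17 to 0.005 M, 23 °C; then H2O, aq. NaHCO3
Reagents that add atoms: none
Why: Proposed new method: zerovalent nickel binds the alkyne, opens the terminal oxirane of 17 at its CH2 carbon (C9) by SN2-type oxidative addition and inserts the alkyne syn, so that C9 bonds to the methyl-bearing alkyne carbon C10 in an oxanickelacycle; ethyl transfer from Et3B to nickel, β-hydride elimination of ethene and C–H reductive elimination with retention then place H on C1 cis to C9, which is the E ring olefin, and leave O8 as the borinate 18. The closest known reaction type is the Ni(cod)2/trialkylphosphine/Et3B reductive coupling of alkynes with terminal epoxides, which is known intermolecularly, for five- and six-membered rings and for a fourteen-membered lactone, but not for a ten-membered carbocycle with an endocyclic E olefin. The ten-membered ring closes in the endo mode with respect to the alkyne (10-endo-dig, both alkyne carbons end up in the ring), and the oxirane is opened at its terminal carbon so that C8 becomes a ring atom. No new sp3 stereocentre is formed: C8 keeps the configuration set in step 8 because its C–O bond is not broken, and the E geometry follows from the syn addition. The step needs C10-over-C1 regioselectivity, terminal-over-trisubstituted oxirane selectivity and cyclisation over oligomerisation: the small methyl terminus favours C–C bond formation at C10, the alternative bond to C1 would give a nine-membered ring holding a trans-oxirane, the C4–C5 oxirane is too hindered for SN2-type insertion, and the trans-oxirane together with the three contiguous branched carbons C6–C8 folds the chain so that C9 lies near C10 under high dilution.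

Step 11
Reactants: 20 4-hydroxybenzoic acid
Product: 22 4-[(tert-butyldimethylsilyl)oxy]benzoic acid, via bis-silylated 4-hydroxybenzoic acid 21 (not isolated)
Conditions: t-BuMe2SiCl (2.2 equiv), imidazole, DMF, 23 °C; then THF–AcOH–H2O, 23 °C
Reagents that add atoms: tert-butyldimethylsilyl chloride, CC(C)(C)[Si](C)(C)Cl
Why: Exhaustive silylation followed by selective hydrolysis of the much more labile silyl ester should leave the aryl silyl ether in place.

Step 12
Reactants: 19 (1(10)E,4R,5R,6R,7R,8R)-4,5-epoxy-6-[(triethylsilyl)oxy]germacr-1(10)-en-8-ol; 22 4-[(tert-butyldimethylsilyl)oxy]benzoic acid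
Product: 23 (1(10)E,4R,5R,6R,7R,8R)-4,5-epoxy-6-[(triethylsilyl)oxy]germacr-1(10)-en-8-yl 4-[(tert-butyldimethylsilyl)oxy]benzoate
Conditions: DCC, DMAP, CH2Cl2, 23 to 40 °C
Reagents that add atoms: none
Why: Steglich esterification acylates the single free secondary hydroxyl at C8 with retention under non-acidic conditions, which the epoxy-ene ring system should tolerate.

Step 13
Reactants: 23 (1(10)E,4R,5R,6R,7R,8R)-4,5-epoxy-6-[(triethylsilyl)oxy]germacr-1(10)-en-8-yl 4-[(tert-butyldimethylsilyl)oxy]benzoate
Product: 24 (1(10)E,4R,5R,6R,7S,8R)-4,5-epoxy-6-hydroxygermacr-1(10)-en-8-yl 4-hydroxybenzoate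
Conditions: Bu4NF, AcOH (1:1), THF, 0 °C
Reagents that add atoms: none
Why: Acetic acid-buffered fluoride should cleave the aryl silyl ether and the triethylsilyl ether in one operation while avoiding base-induced acyl migration from O8 to O6 and acid-induced transannular opening of the oxirane.

**Compound list**

1 | pent-3-yn-1-ol | CC#CCCO | starting material
2 | 5-bromopent-2-yne | CC#CCCBr | intermediate
3 | ethyl but-2-ynoate | CC#CC(=O)OCC | starting material
4 | pent-3-yn-1-ylmagnesium bromide | CC#CCC[Mg]Br | intermediate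
5 | pent-3-yn-1-ylcopper (magnesium bromide complex) | CC#CCC[Cu] | intermediate
6 | ethyl (2Z)-2-cuprio-3-methyloct-2-en-6-ynoate (alkenylcopper adduct) | [Cu]/C(C(=O)OCC)=C(/C)CCC#CC | intermediate
7 | ethyl (2E)-3-methyloct-2-en-6-ynoate | CCOC(=O)/C=C(\C)CCC#CC | intermediate
8 | (2E)-3-methyloct-2-en-6-yn-1-ol | OC/C=C(\C)CCC#CC | intermediate
9 | [(2R,3R)-3-methyl-3-(pent-3-yn-1-yl)oxiran-2-yl]methanol | CC#CCC[C@@]1(C)O[C@@H]1CO | intermediate
10 | (2S,3R)-3-methyl-3-(pent-3-yn-1-yl)oxirane-2-carbaldehyde | CC#CCC[C@@]1(C)O[C@@H]1C=O | intermediate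
11 | 4-methylpent-1-en-3-ol (racemic) | CC(C)C(O)C=C | starting material
12 | bis(pinacolato)diboron | CC1(C)OB(OC1(C)C)B1OC(C)(C)C(C)(C)O1 | starting material
13 | 2-[(2E)-4-methylpent-2-en-1-yl]-4,4,5,5-tetramethyl-1,3,2-dioxaborolane | CC(C)/C=C/CB1OC(C)(C)C(C)(C)O1 | intermediate
14 | pinacol borate ester of 15 (O6–B) | CC#CCC[C@@]1(C)O[C@@H]1[C@H](OB2OC(C)(C)C(C)(C)O2)[C@H](C(C)C)C=C | intermediate
15 | (1R,2R)-1-[(2R,3R)-3-methyl-3-(pent-3-yn-1-yl)oxiran-2-yl]-2-(propan-2-yl)but-3-en-1-ol | CC#CCC[C@@]1(C)O[C@@H]1[C@H](O)[C@H](C(C)C)C=C | intermediate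
16 | (1R,2S)-3-methyl-1-[(2R,3R)-3-methyl-3-(pent-3-yn-1-yl)oxiran-2-yl]-2-[(2S)-oxiran-2-yl]butan-1-ol | CC#CCC[C@@]1(C)O[C@@H]1[C@H](O)[C@H](C(C)C)[C@H]2CO2 | intermediate
17 | triethyl{(1R,2R)-3-methyl-1-[(2R,3R)-3-methyl-3-(pent-3-yn-1-yl)oxiran-2-yl]-2-[(2S)-oxiran-2-yl]butoxy}silane | CC#CCC[C@@]1(C)O[C@@H]1[C@H](O[Si](CC)(CC)CC)[C@H](C(C)C)[C@H]2CO2 | intermediate
18 | (1(10)E,4R,5R,6R,7R,8R)-4,5-epoxy-6-[(triethylsilyl)oxy]germacr-1(10)-en-8-yl diethylborinate | C/C1=C\CC[C@@]2(C)O[C@@H]2[C@H](O[Si](CC)(CC)CC)[C@H](C(C)C)[C@H](OB(CC)CC)C1 | intermediate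
19 | (1(10)E,4R,5R,6R,7R,8R)-4,5-epoxy-6-[(triethylsilyl)oxy]germacr-1(10)-en-8-ol | C/C1=C\CC[C@@]2(C)O[C@@H]2[C@H](O[Si](CC)(CC)CC)[C@H](C(C)C)[C@H](O)C1 | intermediate
20 | 4-hydroxybenzoic acid | OC(=O)c1ccc(O)cc1 | starting material
21 | tert-butyldimethylsilyl 4-[(tert-butyldimethylsilyl)oxy]benzoate | CC(C)(C)[Si](C)(C)OC(=O)c1ccc(O[Si](C)(C)C(C)(C)C)cc1 | intermediate
22 | 4-[(tert-butyldimethylsilyl)oxy]benzoic acid | OC(=O)c1ccc(O[Si](C)(C)C(C)(C)C)cc1 | intermediate
23 | (1(10)E,4R,5R,6R,7R,8R)-4,5-epoxy-6-[(triethylsilyl)oxy]germacr-1(10)-en-8-yl 4-[(tert-butyldimethylsilyl)oxy]benzoate | C/C1=C\CC[C@@]2(C)O[C@@H]2[C@H](O[Si](CC)(CC)CC)[C@H](C(C)C)[C@H](OC(=O)c2ccc(O[Si](C)(C)C(C)(C)C)cc2)C1 | intermediate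
24 | (1(10)E,4R,5R,6R,7S,8R)-4,5-epoxy-6-hydroxygermacr-1(10)-en-8-yl 4-hydroxybenzoate | C/C1=C\CC[C@@]2(C)O[C@@H]2[C@H](O)[C@H](C(C)C)[C@H](OC(=O)c2ccc(O)cc2)C1 | target

**Step count and risk**

Total step count: 13. Longest linear sequence: 11 steps (1–5, 7–10, 12, 13).

Steps most likely to fail:

1. Step 10 (key step). The closure may lose out to oligomerisation, to bond formation at C1 instead of C10 (nine-membered ring with an exocyclic olefin), or to nickel-promoted isomerisation of the terminal oxirane to a carbonyl compound. The fallback sets out from 17 and comes back at 19; it uses two reaction types that are known for open-chain partners and fixes the olefin geometry before ring closure. Syn hydrozirconation of the methyl-capped alkyne with excess Cp2Zr(H)Cl in THF, equilibrated so that zirconium sits on the methyl-bearing carbon, should give the alkenylzirconocene chloride F1. Iodinolysis with I2 at 0 °C should give the (E)-alkenyl iodide F2 with retention. F2 would then be cyclised by nickel-catalysed reductive cross-electrophile coupling of the alkenyl iodide with the terminal oxirane under iodide co-catalysis (NiBr2·glyme, 4,4′-di-tert-butyl-2,2′-bipyridine, NaI, Et3N·HCl, Mn powder, DMPU, high dilution). Iodide activates the oxirane at C9 and the alkenylnickel species captures the C9 radical, which should give 19 directly.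

2. Step 8. Facial discrimination on a terminal olefin may be poor, and the vanadium Lewis acid may open the neighbouring epoxy alcohol. The fallback sets out from 15 and comes back at 16. The alcohol is converted with Boc2O and DMAP in MeCN into the tert-butyl carbonate F3. IBr in toluene at −85 °C should then close the six-membered cyclic iodocarbonate F4; the carbonyl oxygen captures the iodonium ion through a chair with both ring substituents equatorial, which gives the 1,3-syn relationship. Brief treatment of F4 with K2CO3 in MeOH at 0 °C cleaves the carbonate, and the C8 alkoxide displaces iodide to give 16.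

3. Step 7. The Brønsted acid catalyst may open or rearrange the trisubstituted oxirane of 10, and facial control may erode if an uncatalysed background reaction competes. The fallback sets out from 10 and 11 and comes back at 15, replacing catalyst control by a stoichiometric, acid-free chromium reagent. PBr3 in Et2O at 0 °C converts 11 with allylic transposition into (2E)-1-bromo-4-methylpent-2-ene F5. CrCl2 (divalent chromium) in THF at 0 °C turns F5 into the γ-substituted allylchromium reagent, which adds to 10 in a Nozaki–Hiyama allylation. The chair transition state should give the C6/C7 anti relationship, and the dipole-minimised conformation of the epoxy aldehyde should set C6; a minor C6 epimer would be removed by chromatography.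

Further compounds
F1 | step 10 | chlorobis(cyclopentadienyl)zirconium alkenyl complex of 17 (Zr on C10, cis to H on C1) | C/C(=C\CC[C@@]1(C)O[C@@H]1[C@H](O[Si](CC)(CC)CC)[C@H](C(C)C)[C@H]2CO2)[Zr](Cl)(C3C=CC=C3)C4C=CC=C4
F2 | step 10 | triethyl{(1R,2R)-1-[(2R,3R)-3-[(3E)-4-iodopent-3-en-1-yl]-3-methyloxiran-2-yl]-3-methyl-2-[(2S)-oxiran-2-yl]butoxy}silane | C/C(I)=C\CC[C@@]1(C)O[C@@H]1[C@H](O[Si](CC)(CC)CC)[C@H](C(C)C)[C@H]2CO2
F3 | step 8 | tert-butyl carbonate of 15 (at O6) | CC#CCC[C@@]1(C)O[C@@H]1[C@H](OC(=O)OC(C)(C)C)[C@H](C(C)C)C=C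
F4 | step 8 | cyclic iodocarbonate: 1,3-dioxan-2-one spanning O6 and O8 with iodomethyl on C8 (C6/C8 syn, isopropyl anti) | CC#CCC[C@@]1(C)O[C@@H]1[C@@H]2OC(=O)O[C@H](CI)[C@H]2C(C)C
F5 | step 7 | (2E)-1-bromo-4-methylpent-2-ene | CC(C)/C=C/CBr
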